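**Plan** (germacrane numbering: ring C1–C10, lactone C11–C13, C14 on C10, C15 on C4)

1. Cuts, in retrosynthetic order: the C8–O acyl bond; the C12 carbonyl (allylic oxidation) and C7–C11 (gold-catalysed attack of a C7=C8 silyl enol ether on a propargyl group carried by O6); C9–C10 and O–C10 together (oxonium-ylide [2,3] shift, which cleaves an O–C7 bond that is not in the target); C3–H and C2–C3 (ester enolate, then Et3SiH, on a lactone); C4=C5 (ring-closing metathesis).
2. Forward: (3R,4R)-hexa-1,5-diene-3,4-diol → six-membered dihydropyranone O–C3–C4=C5–C6–C7 (C4=C5 held Z) → all-cis dihydropyran diazo ketone → in one step the oxolane and the nine-membered oxacycle (= the ten-membered carbocycle) → fused 3-methyleneoxolane → lactone. The medium ring is never closed end to end.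
3. Stereochemistry: C6 is a diol centre; the other diol centre (C7) directs hydride to C3 and is then erased in the key step; C10 follows from C3 because only the cis-bridged bicycle can form; C1 by exo hydride attack; C7 is set again by delivery of C11 from O6, both enol ether isomers converging; C8 by hydride anti to the new C7–C11 bond.
4. Enabling feature: the ether oxygen bridges C3 and C10 and the oxygen-bearing C1 is next to C10, so the oxolane O–C3–C2–C1–C10 spanning the ring O–C3–C4=C5–C6–C7–C8–C9–C10 is the product pattern of a diazo-ketone-derived oxonium ylide that moves an allyl group from O to C10. Because C7 lies three atoms beyond the Z olefin, O, C3, C4, C5, C6 and C7 can first form a 3,6-dihydro-2H-pyran whose C7 carries the migrating 2-silyloxyallyl unit (C8, C9).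

Key step: step 9

Remark: diazoethane (15) is taken as a freshly prepared ethereal solution from commercial N-ethyl-N-nitrosourea. Compound 19 is expected as a mixture of C7=C8 enol ether isomers; both are carried on because step 12 turns either into the same ketone.

**Step 1**
Reactants: 1 (3R,4R)-hexa-1,5-diene-3,4-diol; 2 3-bromo-1-(trimethylsilyl)prop-1-yne
Product: 3 (3R,4R)-4-{[3-(trimethylsilyl)prop-2-yn-1-yl]oxy}hexa-1,5-dien-3-ol
Conditions: Ag2O (1.5 equiv), 2 (1.1 equiv), CH2Cl2, rt, dark
Reagents that add atoms: none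
Why: Silver(I) oxide-mediated Williamson monoalkylation of a symmetric diol; the C2 axis makes both hydroxyls equivalent, so one mono-ether results and neither stereocentre (future C6 and the relay centre C7) is touched.

**Step 2**
Reactants: 3; 4 2-methylprop-2-enoyl chloride (methacryloyl chloride)
Product: 5 (3R,4R)-4-{[3-(trimethylsilyl)prop-2-yn-1-yl]oxy}hexa-1,5-dien-3-yl 2-methylprop-2-enoate
Conditions: Et3N, DMAP (cat.), CH2Cl2, 0 °C
Reagents that add atoms: none
Why: DMAP-catalysed acylation of the remaining secondary alcohol by an acid chloride (nucleophilic catalysis), with no stereocentre involved.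

**Step 3**
Reactants: 5
Product: 6 (5R,6R)-6-ethenyl-3-methyl-5-{[3-(trimethylsilyl)prop-2-yn-1-yl]oxy}-5,6-dihydro-2H-pyran-2-one
Conditions: Hoveyda–Grubbs II (5 mol %), toluene (5 mM), 80 °C
Reagents that add atoms: none
Why: Ring-closing metathesis between the methacrylate and the homoallylic vinyl group should close the six-membered α-methyl unsaturated δ-lactone in preference to the five-membered butenolide, the silyl-capped alkyne stays out of enyne metathesis, and the ring fixes the future C4=C5 olefin as Z.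

**Step 4**
Reactants: 6; 7 tert-butyl acetate
Product: 9 tert-butyl 2-[(5R,6R)-6-ethenyl-2-hydroxy-3-methyl-5-{[3-(trimethylsilyl)prop-2-yn-1-yl]oxy}-5,6-dihydro-2H-pyran-2-yl]acetate (hemiketal, both anomers), via lithium enolate of tert-butyl acetate 8 (not isolated)
Conditions: LDA, THF, −78 °C; then 6, −78 °C; AcOH quench at −78 °C
Reagents that add atoms: none
Why: Claisen-type 1,2-addition of a lithium ester enolate to the lactone carbonyl under kinetic control at −78 °C (s-trans-locked, α-methylated enoate; tetrahedral adduct kept until the cold quench) should give the hemiketal, as in the first half of a Kishi C-glycoside synthesis.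

**Step 5**
Reactants: 9
Product: 11 2-[(2S,5R,6R)-6-ethenyl-3-methyl-5-{[3-(trimethylsilyl)prop-2-yn-1-yl]oxy}-5,6-dihydro-2H-pyran-2-yl]acetic acid (all-cis), via tert-butyl ester 10 (not isolated)
Conditions: Et3SiH (3 equiv), TFA, CH2Cl2, −40 → 0 °C
Reagents that add atoms: none
Why: Ionic hydrogenation (Kishi reduction): the allylic oxocarbenium ion should take hydride from Et3SiH at the oxocarbenium carbon (C3) axially, on the face anti to both the C6 ether and the C7 vinyl group, which sets C3 (S) with the acetic acid chain cis to both, and TFA then cleaves the tert-butyl ester.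

**Step 6**
Reactants: 11
Product: 12 2-[(2S,5R,6S)-6-acetyl-3-methyl-5-{[3-(trimethylsilyl)prop-2-yn-1-yl]oxy}-5,6-dihydro-2H-pyran-2-yl]acetic acid
Conditions: Pd(Quinox)Cl2 (5 mol %), AgSbF6 (12 mol %), aq. TBHP, CH2Cl2, 0 °C → rt
Reagents that add atoms: tert-butyl hydroperoxide, CC(C)(C)OO
Why: Catalyst-controlled Tsuji–Wacker oxidation, which turns terminal olefins bearing an allylic oxygen into methyl ketones and should leave the trisubstituted ring olefin and the silyl alkyne alone.

**Step 7**
Reactants: 12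
Product: 14 2-[(2S,5R,6S)-3-methyl-6-{1-[(triisopropylsilyl)oxy]ethenyl}-5-{[3-(trimethylsilyl)prop-2-yn-1-yl]oxy}-5,6-dihydro-2H-pyran-2-yl]acetic acid, via dilithium carboxylate enolate of 12 13 (not isolated)
Conditions: LDA (2.1 equiv), THF, −78 °C; TIPSOTf (1.05 equiv), −78 °C; AcOH (1 equiv), cold pH 6 work-up
Reagents that add atoms: triisopropylsilyl trifluoromethanesulfonate, CC(C)[Si](C(C)C)(C(C)C)OS(=O)(=O)C(F)(F)F
Why: Kinetic enolate trapping: after the carboxylate has consumed the first equivalent of base the methyl ketone is deprotonated at CH3, and the more nucleophilic enolate oxygen is silylated, which gives the 2-silyloxyallyl unit regiospecifically.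

**Step 8**
Reactants: 14; 15 diazoethane
Product: 17 3-diazo-1-[(2S,5R,6S)-3-methyl-6-{1-[(triisopropylsilyl)oxy]ethenyl}-5-{[3-(trimethylsilyl)prop-2-yn-1-yl]oxy}-5,6-dihydro-2H-pyran-2-yl]butan-2-one, via isobutyl carbonic mixed anhydride of 14 16 (not isolated)
Conditions: iBuOCOCl, Et3N, THF/Et2O, −20 °C; then 15 in Et2O, −20 → 0 °C
Reagents that add atoms: none
Why: Acylation of a diazoalkane by a mixed carbonic anhydride (Arndt–Eistert-type diazo ketone synthesis) brings in C10 and its methyl group C14 under neutral conditions that the enol ether tolerates.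

**Step 9**
Reactants: 17
Product: 19 (1S,4R,8S,2Z)-2,8-dimethyl-6-[(triisopropylsilyl)oxy]-4-{[3-(trimethylsilyl)prop-2-yn-1-yl]oxy}-11-oxabicyclo[6.2.1]undeca-2,5-dien-9-one (bicyclo C1, C4, C8, C9 = target C3, C6, C10, C1; 5E/5Z mixture, 5E drawn), via bicyclic oxonium ylide 18 (not isolated)
Conditions: Cu(hfacac)2 (10 mol %), CH2Cl2, reflux, slow addition of 17 (5 mM)
Reagents that add atoms: none
Why: The copper catalyst should decompose the diazo ketone to an electrophilic carbenoid at C10 that is captured by a lone pair of the ring oxygen, closing the five-membered ring O–C3–C2–C1–C10 as oxonium ylide 18 (five-membered heteroatom capture, the usual mode for a β-alkoxy diazo ketone); the ylide carbon then bonds to C9, the terminus of the 2-silyloxyallyl group on C7, in a concerted suprafacial [2,3]-sigmatropic shift through a five-centre envelope (C10–O–C7–C8–C9) that cleaves O–C7 and enlarges the six-membered ring by three atoms to the nine-membered oxacycle, i.e. the ten-membered carbocycle C1–C10, by ring expansion and not by end-to-end closure. The closest known reaction is the copper-catalysed oxonium-ylide formation/[2,3] ring expansion of 2-alkenyl tetrahydropyrans bearing a diazo ketone side chain to 11-oxabicyclo[6.2.1]undecenones. The new quaternary centre C10 is controlled by C3: the allyl terminus can only reach the face of the ylide carbon that gives the cis-bridged bicycle, so C9 ends cis to C4 and the methyl group exo (10S). The C7 centre, having relayed the chirality of the diol to C3 in step 5, becomes sp2, and the geometry of the new C7=C8 enol ether does not matter because step 12 converts both isomers into one ketone. The step needs ylide formation to win over 1,2-hydride shift of the methyl-bearing carbenoid and over cyclopropanation of C4=C5, and [2,3] to win over [1,2] shift: the electrophilic Cu(II) hexafluoroacetylacetonate favours attack by the ether oxygen, cyclopropanation would have to join two fully substituted carbons, and the endocyclic C3–O bond cannot align with the C4=C5 π system, so only the exocyclic allyl group can migrate.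

**Step 10**
Reactants: 19
Product: 21 (1S,4R,8S,9S,2Z)-2,8-dimethyl-4-(prop-2-yn-1-yloxy)-6-[(triisopropylsilyl)oxy]-11-oxabicyclo[6.2.1]undeca-2,5-dien-9-ol, via C-silylated alcohol 20 (not isolated)
Conditions: NaBH4, MeOH, −20 °C; then K2CO3, rt
Reagents that add atoms: none
Why: Borohydride reduction of the C1 ketone from the exo face (the side of the oxygen bridge; the endo face is covered by the C4–C9 bridge, as in 7-oxanorbornan-2-ones) should give the endo (1S) alcohol while the silyl enol ether masks C8, and carbonate-catalysed methanolysis then removes the alkynyl silane.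

**Step 11**
Reactants: 21
Product: 22 tert-butyldimethylsilyl ether of 21 at O1 (target numbering)
Conditions: TBSOTf, 2,6-lutidine, CH2Cl2, −78 → 0 °C
Reagents that add atoms: tert-butyldimethylsilyl trifluoromethanesulfonate, CC(C)(C)[Si](C)(C)OS(=O)(=O)C(F)(F)F
Why: Silylation of a hindered secondary alcohol with a silyl triflate and a hindered base, so that steps 14 and 15 act only at O8 and C12.

**Step 12**
Reactants: 22
Product: 23 tricyclic ketone (target numbering): target skeleton in which O6–C12H2–C11(=C13H2)–C7 is a 3-methyleneoxolane, C8 is C=O and O1 carries TBS; C1, C3, C6, C7, C10 as in the target (H6/H7 trans), 4Z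
Conditions: Ph3PAuCl (10 mol %), AgBF4 (10 mol %), CH2Cl2/MeOH (10:1), 40 °C
Reagents that add atoms: none
Why: Gold(I)-catalysed 5-exo-dig carbocyclisation of a silyl enol ether onto a terminal alkyne (Conia-ene type): C7 of the enol ether is far more nucleophilic than the C4=C5 olefin, C11 is delivered from the O6 tether to the face of C7 syn to O6 with H6 eclipsing the enol ether plane (A1,3 strain), which should set C7 with H6/H7 trans from either enol ether isomer, and protodeauration leaves the exocyclic methylene and the C8 ketone.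

**Step 13**
Reactants: 23
Product: 24 8β-alcohol (8R) derived from 23, otherwise unchanged
Conditions: L-selectride, THF, −78 °C; H2O quench
Reagents that add atoms: none
Why: Addition of a bulky trialkylborohydride to the C8 ketone anti to the C7–C11 bond of the fused ring (Felkin-type approach from the α face) should give the 8R alcohol.

**Step 14**
Reactants: 24; 25 angelic acid [(Z)-2-methylbut-2-enoic acid]
Product: 27 8-O-angelate of 24, via angelic 2,4,6-trichlorobenzoic anhydride 26 (not isolated)
Conditions: 25, 2,4,6-trichlorobenzoyl chloride, Et3N, toluene, rt; then 24, 80 °C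
Reagents that add atoms: none
Why: Yamaguchi esterification through the 2,4,6-trichlorobenzoyl mixed anhydride, the standard way to acylate hindered alcohols with angelic acid without Z→E isomerisation to the tiglate; C8 keeps its configuration.

**Step 15**
Reactants: 27
Product: 28 1-O-TBS ether of the target (C12 now C=O)
Conditions: CrO3, 3,5-dimethylpyrazole, CH2Cl2, −20 °C
Reagents that add atoms: chromium trioxide, O=[Cr](=O)=O
Why: Chromium(VI)–3,5-dimethylpyrazole allylic oxidation of C12, the only CH2 that is both allylic and α to a ring oxygen, should convert the 3-methyleneoxolane into the α-methylene-γ-butyrolactone (known oxidation of cyclic allylic ethers to lactones).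

**Step 16**
Reactants: 28
Product: 29 target, CNP0213894.1
Conditions: HF·pyridine, pyridine/THF, 0 °C → rt
Reagents that add atoms: none
Why: Fluoride-mediated silyl ether cleavage under buffered conditions that should leave the angelate and the α-methylene lactone untouched.

**Compound list**

1 | (3R,4R)-hexa-1,5-diene-3,4-diol | C=C[C@@H](O)[C@H](O)C=C | starting material
2 | 3-bromo-1-(trimethylsilyl)prop-1-yne | C[Si](C)(C)C#CCBr | starting material
3 | (3R,4R)-4-{[3-(trimethylsilyl)prop-2-yn-1-yl]oxy}hexa-1,5-dien-3-ol | C=C[C@@H](O)[C@H](OCC#C[Si](C)(C)C)C=C | intermediate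
4 | 2-methylprop-2-enoyl chloride | CC(=C)C(Cl)=O | starting material
5 | (3R,4R)-4-{[3-(trimethylsilyl)prop-2-yn-1-yl]oxy}hexa-1,5-dien-3-yl 2-methylprop-2-enoate | C=C[C@@H](OC(=O)C(C)=C)[C@H](OCC#C[Si](C)(C)C)C=C | intermediate
6 | (5R,6R)-6-ethenyl-3-methyl-5-{[3-(trimethylsilyl)prop-2-yn-1-yl]oxy}-5,6-dihydro-2H-pyran-2-one | C=C[C@H]1OC(=O)C(C)=C[C@H]1OCC#C[Si](C)(C)C | intermediate
7 | tert-butyl acetate | CC(=O)OC(C)(C)C | starting material
8 | lithium enolate of tert-butyl acetate (not isolated) | [Li+].C=C([O-])OC(C)(C)C | intermediate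
9 | tert-butyl 2-[(5R,6R)-6-ethenyl-2-hydroxy-3-methyl-5-{[3-(trimethylsilyl)prop-2-yn-1-yl]oxy}-5,6-dihydro-2H-pyran-2-yl]acetate (both anomers) | C=C[C@H]1OC(O)(CC(=O)OC(C)(C)C)C(C)=C[C@H]1OCC#C[Si](C)(C)C | intermediate
10 | tert-butyl 2-[(2S,5R,6R)-6-ethenyl-3-methyl-5-{[3-(trimethylsilyl)prop-2-yn-1-yl]oxy}-5,6-dihydro-2H-pyran-2-yl]acetate (not isolated) | C=C[C@H]1O[C@@H](CC(=O)OC(C)(C)C)C(C)=C[C@H]1OCC#C[Si](C)(C)C | intermediate
11 | 2-[(2S,5R,6R)-6-ethenyl-3-methyl-5-{[3-(trimethylsilyl)prop-2-yn-1-yl]oxy}-5,6-dihydro-2H-pyran-2-yl]acetic acid | C=C[C@H]1O[C@@H](CC(O)=O)C(C)=C[C@H]1OCC#C[Si](C)(C)C | intermediate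
12 | 2-[(2S,5R,6S)-6-acetyl-3-methyl-5-{[3-(trimethylsilyl)prop-2-yn-1-yl]oxy}-5,6-dihydro-2H-pyran-2-yl]acetic acid | CC(=O)[C@H]1O[C@@H](CC(O)=O)C(C)=C[C@H]1OCC#C[Si](C)(C)C | intermediate
13 | dilithium carboxylate enolate of 12 (not isolated) | [Li+].[Li+].C=C([O-])[C@H]1O[C@@H](CC([O-])=O)C(C)=C[C@H]1OCC#C[Si](C)(C)C | intermediate
14 | 2-[(2S,5R,6S)-3-methyl-6-{1-[(triisopropylsilyl)oxy]ethenyl}-5-{[3-(trimethylsilyl)prop-2-yn-1-yl]oxy}-5,6-dihydro-2H-pyran-2-yl]acetic acid | C=C(O[Si](C(C)C)(C(C)C)C(C)C)[C@H]1O[C@@H](CC(O)=O)C(C)=C[C@H]1OCC#C[Si](C)(C)C | intermediate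
15 | diazoethane | CC=[N+]=[N-] | starting material
16 | mixed anhydride of 14 with isobutyl hydrogen carbonate (not isolated) | C=C(O[Si](C(C)C)(C(C)C)C(C)C)[C@H]1O[C@@H](CC(=O)OC(=O)OCC(C)C)C(C)=C[C@H]1OCC#C[Si](C)(C)C | intermediate
17 | 3-diazo-1-[(2S,5R,6S)-3-methyl-6-{1-[(triisopropylsilyl)oxy]ethenyl}-5-{[3-(trimethylsilyl)prop-2-yn-1-yl]oxy}-5,6-dihydro-2H-pyran-2-yl]butan-2-one | C=C(O[Si](C(C)C)(C(C)C)C(C)C)[C@H]1O[C@@H](CC(=O)C(C)=[N+]=[N-])C(C)=C[C@H]1OCC#C[Si](C)(C)C | intermediate
18 | bicyclic oxonium ylide: ring oxygen bonded to C3, C7 and the ylide carbon C10 (not isolated) | C=C(O[Si](C(C)C)(C(C)C)C(C)C)[C@H]1[O+]2[C@@H](CC(=O)[C-]2C)C(C)=C[C@H]1OCC#C[Si](C)(C)C | intermediate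
19 | (1S,4R,8S,2Z)-2,8-dimethyl-6-[(triisopropylsilyl)oxy]-4-{[3-(trimethylsilyl)prop-2-yn-1-yl]oxy}-11-oxabicyclo[6.2.1]undeca-2,5-dien-9-one (5E drawn) | C[C@@]12O[C@@H](CC1=O)/C(C)=C\[C@@H](OCC#C[Si](C)(C)C)/C=C(O[Si](C(C)C)(C(C)C)C(C)C)\C2 | intermediate
20 | (1S,4R,8S,9S,2Z)-2,8-dimethyl-6-[(triisopropylsilyl)oxy]-4-{[3-(trimethylsilyl)prop-2-yn-1-yl]oxy}-11-oxabicyclo[6.2.1]undeca-2,5-dien-9-ol (not isolated) | C[C@@]12O[C@@H](C[C@@H]1O)/C(C)=C\[C@@H](OCC#C[Si](C)(C)C)/C=C(O[Si](C(C)C)(C(C)C)C(C)C)\C2 | intermediate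
21 | (1S,4R,8S,9S,2Z)-2,8-dimethyl-4-(prop-2-yn-1-yloxy)-6-[(triisopropylsilyl)oxy]-11-oxabicyclo[6.2.1]undeca-2,5-dien-9-ol | C[C@@]12O[C@@H](C[C@@H]1O)/C(C)=C\[C@@H](OCC#C)/C=C(O[Si](C(C)C)(C(C)C)C(C)C)\C2 | intermediate
22 | 9-O-tert-butyldimethylsilyl ether of 21 (O1 in target numbering) | C[C@@]12O[C@@H](C[C@@H]1O[Si](C)(C)C(C)(C)C)/C(C)=C\[C@@H](OCC#C)/C=C(O[Si](C(C)C)(C(C)C)C(C)C)\C2 | intermediate
23 | tricyclic 8-ketone: target skeleton with C12 as CH2 (3-methyleneoxolane), C8=O, O1–TBS; C1, C3, C6, C7, C10 as in the target | C=C1CO[C@@H]2/C=C(/C)[C@@H]3C[C@H](O[Si](C)(C)C(C)(C)C)[C@](C)(CC(=O)[C@@H]12)O3 | intermediate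
24 | 8R (8β) alcohol from 23 | C=C1CO[C@@H]2/C=C(/C)[C@@H]3C[C@H](O[Si](C)(C)C(C)(C)C)[C@](C)(C[C@@H](O)[C@@H]12)O3 | intermediate
25 | angelic acid, (Z)-2-methylbut-2-enoic acid | C/C=C(/C)C(O)=O | starting material
26 | angelic 2,4,6-trichlorobenzoic anhydride (not isolated) | C/C=C(/C)C(=O)OC(=O)c1c(Cl)cc(Cl)cc1Cl | intermediate
27 | 8-O-angelate of 24 | C=C1CO[C@@H]2/C=C(/C)[C@@H]3C[C@H](O[Si](C)(C)C(C)(C)C)[C@](C)(C[C@@H](OC(=O)/C(C)=C\C)[C@@H]12)O3 | intermediate
28 | 1-O-tert-butyldimethylsilyl ether of the target | C=C1C(=O)O[C@@H]2/C=C(/C)[C@@H]3C[C@H](O[Si](C)(C)C(C)(C)C)[C@](C)(C[C@@H](OC(=O)/C(C)=C\C)[C@@H]12)O3 | intermediate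
29 | CNP0213894.1: (1S,3S,6R,7R,8R,10S,4Z)-8-angeloyloxy-3,10-epoxy-1-hydroxygermacra-4,11(13)-dien-6,12-olide | C=C1C(=O)O[C@@H]2/C=C(/C)[C@@H]3C[C@H](O)[C@](C)(C[C@@H](OC(=O)/C(C)=C\C)[C@@H]12)O3 | target

**Step count**

Total steps: 16. Longest linear sequence: 16 (from 1).

**Steps most likely to fail**

Step 9 (key step). The methyl-bearing copper carbenoid may undergo 1,2-hydride shift to a vinyl ketone, or add to the neighbouring C4=C5 olefin (cyclopropanation), faster than it is captured by the ring oxygen; a [1,2] shift of the ylide is a further leak. Fallback, from 14, returning at 20: the acid 14 is homologated (carbonyldiimidazole, then magnesium methyl malonate) to the methyl β-keto ester F1, and diazo transfer (p-acetamidobenzenesulfonyl azide, Et3N) gives the α-diazo-β-keto ester F2. This doubly stabilised diazo compound has no β-hydrogen and is a standard substrate for copper-catalysed oxonium-ylide formation and [2,3] shift, which should give the bicyclic β-keto ester F3 with CO2Me on C10 in place of the methyl group. LiAlH4 reduces the ketone (exo attack) and the ester to the diol F4, the primary hydroxyl is converted with 1,1'-thiocarbonyldiimidazole into the imidazolyl thionocarbonate F5, and Barton–McCombie reduction (Bu3SnH, AIBN, toluene, 110 °C) gives 20, which continues with the methanolysis stage of step 10.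

Step 13. Facial selectivity in the hydride addition to C8 may be poor or reversed, since the conformation of the nine-membered ring around C7–C8 decides which face is open. Fallback, from 23, returning at 24: if the reduction gives mainly the 8-epi alcohol F6, it is inverted by Mitsunobu reaction with 4-nitrobenzoic acid (PPh3, DIAD) to the 8R 4-nitrobenzoate F7, and methanolysis (K2CO3, MeOH) gives 24.

Step 4. The ester enolate may add in conjugate fashion to the unsaturated lactone, or deprotonate it at the γ position, instead of adding to the carbonyl group. Fallback, from 6, returning at 9: the lactone 6 is opened with N,O-dimethylhydroxylamine hydrochloride and AlMe3 to the (Z)-hydroxy Weinreb amide F8, which is treated at once with an excess of lithium tert-butyl acetate; acyl substitution at the amide gives the open-chain β-keto ester, which closes to the hemiketal 9 on work-up.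

**Further compounds**

F1 | step 9 | methyl 4-[(2S,5R,6S)-3-methyl-6-{1-[(triisopropylsilyl)oxy]ethenyl}-5-{[3-(trimethylsilyl)prop-2-yn-1-yl]oxy}-5,6-dihydro-2H-pyran-2-yl]-3-oxobutanoate | C=C(O[Si](C(C)C)(C(C)C)C(C)C)[C@H]1O[C@@H](CC(=O)CC(=O)OC)C(C)=C[C@H]1OCC#C[Si](C)(C)C
F2 | step 9 | methyl 2-diazo-4-[(2S,5R,6S)-3-methyl-6-{1-[(triisopropylsilyl)oxy]ethenyl}-5-{[3-(trimethylsilyl)prop-2-yn-1-yl]oxy}-5,6-dihydro-2H-pyran-2-yl]-3-oxobutanoate | C=C(O[Si](C(C)C)(C(C)C)C(C)C)[C@H]1O[C@@H](CC(=O)C(=[N+]=[N-])C(=O)OC)C(C)=C[C@H]1OCC#C[Si](C)(C)C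
F3 | step 9 | analogue of 19 with a methoxycarbonyl group on C10 (bicyclo C8) in place of methyl | COC(=O)[C@@]12O[C@@H](CC1=O)/C(C)=C\[C@@H](OCC#C[Si](C)(C)C)/C=C(O[Si](C(C)C)(C(C)C)C(C)C)\C2
F4 | step 9 | diol: analogue of 20 with hydroxymethyl on C10 in place of methyl | OC[C@@]12O[C@@H](C[C@@H]1O)/C(C)=C\[C@@H](OCC#C[Si](C)(C)C)/C=C(O[Si](C(C)C)(C(C)C)C(C)C)\C2
F5 | step 9 | O-(imidazol-1-ylthiocarbonyl) derivative of F4 at the primary hydroxyl | S=C(OC[C@@]12O[C@@H](C[C@@H]1O)/C(C)=C\[C@@H](OCC#C[Si](C)(C)C)/C=C(O[Si](C(C)C)(C(C)C)C(C)C)\C2)n1ccnc1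
F6 | step 13 | 8-epi alcohol (8S) of 24 | C=C1CO[C@@H]2/C=C(/C)[C@@H]3C[C@H](O[Si](C)(C)C(C)(C)C)[C@](C)(C[C@H](O)[C@@H]12)O3
F7 | step 13 | 8-O-(4-nitrobenzoate) of 24 (8R) | C=C1CO[C@@H]2/C=C(/C)[C@@H]3C[C@H](O[Si](C)(C)C(C)(C)C)[C@](C)(C[C@@H](OC(=O)c4ccc(cc4)[N+](=O)[O-])[C@@H]12)O3
F8 | step 4 | (2Z,4R,5R)-5-hydroxy-N-methoxy-N,2-dimethyl-4-{[3-(trimethylsilyl)prop-2-yn-1-yl]oxy}hepta-2,6-dienamide | C=C[C@@H](O)[C@H](OCC#C[Si](C)(C)C)/C=C(/C)C(=O)N(C)OC
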